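**Retrosynthetic overview**

1. Rings: A = acetoxycyclohexene, B = butenolide, C = epoxycyclohexanol; Ca = the CH3-bearing sp2 carbon joined to the ring-A alkyne, Cb = its CH neighbour. Last disconnection: the C(sp)–Ca bond, made by palladium-catalysed cross-addition of the terminal alkyne C–H of a ring-A enyne across the Ca≡Cb triple bond of a polyenyne that already holds rings B and C. Ca/Cb are carried one oxidation level up (alkyne) and return to the alkene level in the bond-forming event itself, so neither half needs a halide, a metal or a protecting group.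
2. Enabling feature: Ca=Cb is the end of an unbroken conjugated path (Ca=Cb, three further chain C=C bonds, the exocyclic C=C and the ring C=C of butenolide B) that ends in the lactone C=O, and Ca carries only CH3. The alkyne Ca≡Cb is therefore a vinylogous 2-alkynoate whose electrophilic and less hindered carbon is Ca; syn addition of alkynyl and H gives the E trisubstituted alkene directly, and the ring-A alkyne is shielded against self-addition by the gem-dimethyl and vinylic methyl groups.
3. Polyenyne: Suzuki–Miyaura coupling of a 3-bromo-5-ylidenebutenolide with the ring-C E-vinylboronate; ylidenebutenolide: vinylogous aldol condensation of 3-bromofuran-2(5H)-one with a C11 trienynal built from but-2-yn-1-ol.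
4. Ring order: carbocycles A and C are not built but come from (4R,6R)-actinol through one enol triflate (Sonogashira for A; carbonylation, reduction and Sharpless epoxidation, which closes the oxirane of C in step 8); ring B is bought as furan-2(5H)-one; the key step closes no ring.

Key step: step 20

Assumption: (4R,6R)-actinol is taken as a commercially available, enantiopure chiral-pool ketone, so that all four stereocentres derive from its C4 centre and from one reagent-controlled epoxidation.

**Route**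

Step 1
Reactants: 1 (4R,6R)-4-hydroxy-2,2,6-trimethylcyclohexan-1-one (actinol)
Product: 2 (4R,6R)-4-{[tert-butyl(dimethyl)silyl]oxy}-2,2,6-trimethylcyclohexan-1-one
Conditions: tBuMe2SiCl, imidazole, DMF, rt
Reagents that add atoms: tert-butyldimethylsilyl chloride, CC(C)(C)[Si](C)(C)Cl
Why: Imidazole-promoted silyl ether formation on the only hydroxyl; no stereocentre is touched.

Step 2
Reactants: 2 silyl ether of actinol
Product: 3 (4R)-4-{[tert-butyl(dimethyl)silyl]oxy}-2,6,6-trimethylcyclohex-1-en-1-yl trifluoromethanesulfonate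
Conditions: LiN(iPr)2, THF, −78 °C; then PhNTf2, −78 °C → rt
Reagents that add atoms: N-phenylbis(trifluoromethanesulfonimide), O=S(=O)(N(c1ccccc1)S(=O)(=O)C(F)(F)F)C(F)(F)F
Why: Enolisation is possible only towards C6 because C2 is quaternary, so O-sulfonylation of the lithium enolate (enol triflate formation) should give a single tetrasubstituted enol triflate; the C6 centre is removed on purpose and C4 is untouched.

Step 3
Reactants: 3 enol triflate
Product: 4 tert-butyl(dimethyl){[(1R)-3,5,5-trimethyl-4-[(trimethylsilyl)ethynyl]cyclohex-3-en-1-yl]oxy}silane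
Conditions: HC≡CSiMe3, Pd(PPh3)4 (5 mol%), CuI (10 mol%), Et3N, DMF, 50 °C
Reagents that add atoms: ethynyltrimethylsilane, C#C[Si](C)(C)C
Why: Sonogashira coupling of the enol triflate installs the two alkyne carbons of ring A without affecting the silyl ether.

Step 4
Reactants: 4 bis-silylated enyne
Product: 5 (1R)-4-ethynyl-3,5,5-trimethylcyclohex-3-en-1-ol
Conditions: Bu4NF (2.5 equiv), THF, 0 °C → rt
Reagents that add atoms: none
Why: Fluoride-mediated desilylation cleaves the C(sp)–Si and the O–Si bond in one operation.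

Step 5
Reactants: 5 hydroxy enyne
Product: 6 (1R)-4-ethynyl-3,5,5-trimethylcyclohex-3-en-1-yl acetate
Conditions: Ac2O, pyridine, 4-(dimethylamino)pyridine (cat.), CH2Cl2, rt
Reagents that add atoms: acetic anhydride, CC(=O)OC(C)=O
Why: Nucleophile-catalysed acylation puts the ring-A acetate in place before the union, so that the two hydroxyls of the target never have to be told apart.

Step 6
Reactants: 3 enol triflate
Product: 7 methyl (4R)-4-{[tert-butyl(dimethyl)silyl]oxy}-2,6,6-trimethylcyclohex-1-ene-1-carboxylate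
Conditions: CO (1 atm), Pd(OAc)2 (5 mol%), PPh3 (10 mol%), Et3N, MeOH–DMF, 60 °C
Reagents that add atoms: carbon monoxide, [C-]#[O+]; methanol, CO
Why: Palladium-catalysed alkoxycarbonylation of the enol triflate introduces the carbon that becomes the first vinylic carbon on ring C.

Step 7
Reactants: 7 enoate
Product: 8 [(4R)-4-{[tert-butyl(dimethyl)silyl]oxy}-2,6,6-trimethylcyclohex-1-en-1-yl]methanol
Conditions: iBu2AlH (2.2 equiv), CH2Cl2, −78 → 0 °C
Reagents that add atoms: none
Why: 1,2-Reduction of the hindered enoate by the aluminium hydride gives the allylic alcohol needed for directed epoxidation.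

Step 8
Reactants: 8 allylic alcohol
Product: 9 [(1R,4S,6R)-4-{[tert-butyl(dimethyl)silyl]oxy}-2,2,6-trimethyl-7-oxabicyclo[4.1.0]heptan-1-yl]methanol
Conditions: Ti(OiPr)4 (20 mol%), diethyl D-(−)-tartrate (24 mol%), tBuOOH (in decane), 4 Å MS, CH2Cl2, −20 °C
Reagents that add atoms: tert-butyl hydroperoxide, CC(C)(C)OO
Why: Sharpless asymmetric epoxidation under reagent control: with the D-tartrate the titanium-bound peroxide should be delivered to the alkene face anti to the C4 silyloxy group, which sets both oxirane carbons (C1 and C6) in the configuration of ring C.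

Step 9
Reactants: 9 epoxy alcohol
Product: 10 (1S,4S,6R)-4-{[tert-butyl(dimethyl)silyl]oxy}-2,2,6-trimethyl-7-oxabicyclo[4.1.0]heptane-1-carbaldehyde
Conditions: Dess–Martin periodinane, pyridine, CH2Cl2, 0 °C → rt
Reagents that add atoms: none
Why: Dess–Martin oxidation under buffered, non-acidic conditions should give the non-enolisable epoxy aldehyde without opening the oxirane.

Step 10
Reactants: 10 epoxy aldehyde
Product: 11 tert-butyl{[(1R,3S,6R)-6-ethynyl-1,5,5-trimethyl-7-oxabicyclo[4.1.0]heptan-3-yl]oxy}dimethylsilane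
Conditions: MeC(O)C(N2)P(O)(OMe)2, K2CO3, MeOH, 0 °C → rt
Reagents that add atoms: dimethyl (1-diazo-2-oxopropyl)phosphonate, COP(=O)(OC)C(=[N+]=[N-])C(C)=O
Why: Seyferth–Gilbert homologation in the Ohira–Bestmann variant converts the non-enolisable aldehyde into the terminal alkyne under mild base that the oxirane and the silyl ether tolerate.

Step 11
Reactants: 11 epoxy alkyne
Product: 12 tert-butyl(dimethyl){[(1R,3S,6S)-1,5,5-trimethyl-6-[(E)-2-(4,4,5,5-tetramethyl-1,3,2-dioxaborolan-2-yl)ethenyl]-7-oxabicyclo[4.1.0]heptan-3-yl]oxy}silane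
Conditions: pinacolborane (1.5 equiv), (c-C6H11)2BH (10 mol%), neat, rt
Reagents that add atoms: pinacolborane, CC1(C)OBOC1(C)C
Why: Dialkylborane-catalysed hydroboration of the terminal alkyne is a syn, anti-Markovnikov addition with no by-product, which fixes the E geometry of the vinyl link and uses no transition metal that could open the propargylic oxirane.

Step 12
Reactants: 12 silylated vinylboronate
Product: 13 (1R,3S,6S)-1,5,5-trimethyl-6-[(E)-2-(4,4,5,5-tetramethyl-1,3,2-dioxaborolan-2-yl)ethenyl]-7-oxabicyclo[4.1.0]heptan-3-ol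
Conditions: Bu4NF, THF, 0 °C
Reagents that add atoms: none
Why: Fluoride-mediated desilylation frees the ring-C hydroxyl at a stage where no lactone or acetate is present; the pinacol boronate and the oxirane should survive brief exposure at 0 °C.

Step 13
Reactants: 14 but-2-yn-1-ol
Product: 16 ethyl (2E,4E)-octa-2,4-dien-6-ynoate, via but-2-ynal 15 (not isolated)
Conditions: MnO2, CH2Cl2, rt, filter; filtrate added to (EtO)2P(O)CH2CH=CHCO2Et/LiN(SiMe3)2, THF, −78 → 0 °C
Reagents that add atoms: triethyl 4-phosphonocrotonate, CCOC(=O)/C=C/CP(=O)(OCC)OCC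
Why: Oxidation of the propargylic alcohol followed by a Horner–Wadsworth–Emmons reaction of the vinylogous phosphonate should give the (2E,4E)-dienoate, the E geometry following from the stabilised phosphonate anion.

Step 14
Reactants: 16 dienynoate
Product: 17 (2E,4E)-octa-2,4-dien-6-yn-1-ol
Conditions: iBu2AlH (2.2 equiv), CH2Cl2, −78 °C
Reagents that add atoms: none
Why: Aluminium hydride reduction of the ester to the allylic alcohol leaves the diene and the internal alkyne untouched.

Step 15
Reactants: 17 dienynol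
Product: 18 (2E,4E)-octa-2,4-dien-6-ynal
Conditions: MnO2, CH2Cl2, rt
Reagents that add atoms: none
Why: Allylic oxidation with MnO2 gives the dienynal without E/Z isomerisation.

Step 16
Reactants: 18 dienynal
Product: 19 (2E,4E,6E)-2-methyldeca-2,4,6-trien-8-ynal
Conditions: Ph3P=C(Me)CHO, toluene, 80 °C
Reagents that add atoms: 2-(triphenylphosphoranylidene)propanal, CC(C=O)=P(c1ccccc1)(c1ccccc1)c1ccccc1
Why: Wittig reaction with the stabilised formyl ylide gives the E trisubstituted enal, and the α-methyl enal formed is too unreactive to be homologated a second time.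

Step 17
Reactants: 20 furan-2(5H)-one
Product: 22 3-bromofuran-2(5H)-one, via dibromolactone 21 (not isolated)
Conditions: Br2, CH2Cl2, 0 °C → rt; then Et3N, 0 °C
Reagents that add atoms: bromine, BrBr
Why: Bromine addition to the enoate followed by E1cB dehydrobromination (loss of the acidic C3–H and the C4 bromide) gives the α-bromobutenolide.

Step 18
Reactants: 22 3-bromofuran-2(5H)-one; 19 trienynal
Product: 25 (5Z)-3-bromo-5-[(2E,4E,6E)-2-methyldeca-2,4,6-trien-8-yn-1-ylidene]furan-2(5H)-one, via silyloxyfuran 23 (not isolated), via silyl aldol adduct 24 (not isolated)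
Conditions: tBuMe2SiOTf (1.2 equiv), iPr2NEt (3 equiv), CH2Cl2, −78 °C → rt; then DBU (2 equiv), rt, dark
Reagents that add atoms: none
Why: Vinylogous Mukaiyama aldol addition of the in situ 2-silyloxyfuran through its C5 to the aldehyde, then base-induced E1cB loss of silanolate, should give the ylidenebutenolide with the thermodynamically preferred Z exocyclic double bond (chain syn to the ring oxygen, away from C4–H).

Step 19
Reactants: 25 bromo-ylidenebutenolide; 13 ring-C vinylboronate
Product: 26 (5Z)-3-[(E)-2-{(1S,4S,6R)-4-hydroxy-2,2,6-trimethyl-7-oxabicyclo[4.1.0]heptan-1-yl}ethenyl]-5-[(2E,4E,6E)-2-methyldeca-2,4,6-trien-8-yn-1-ylidene]furan-2(5H)-one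
Conditions: Pd(OAc)2 (5 mol%), SPhos (10 mol%), K3PO4 (3 M aq), THF, rt, dark
Reagents that add atoms: none
Why: Suzuki–Miyaura coupling of the activated α-bromo enoate with the E-vinylboronate proceeds with retention of both alkene geometries, and the fully substituted oxirane should not be ionised by zerovalent palladium at room temperature.

Step 20
Reactants: 26 polyenyne with rings B and C; 6 ring-A acetoxy enyne
Product: 27 pyrrhoxanthin (target)
Conditions: 6 (1.5 equiv), Pd(OAc)2 (5 mol%), tris(2,6-dimethoxyphenyl)phosphine (5 mol%), benzene, rt, dark, Ar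
Reagents that add atoms: none
Why: Proposed new method: Pd(OAc)2 and the electron-rich, bulky phosphine convert the terminal C–H of 6 into a divalent palladium acetylide, which adds syn across the Ca≡Cb triple bond of 26 with the alkynyl group going to Ca and palladium to Cb, and protonolysis of the alkenyl–palladium bond by a further molecule of 6 or by AcOH releases 27 and regenerates the acetylide, so that the C(sp)–Ca bond, the Cb–H bond and the alkene geometry arise together with no by-product. The closest known reaction type is the Pd(OAc)2/tris(2,6-dimethoxyphenyl)phosphine-catalysed cross-addition of terminal donor alkynes to 2-alkynoate, ynone and alkynyl sulfone acceptors, which gives (E)-2-en-4-ynoates by the same syn carbopalladation and protonolysis; here the acceptor is a vinylogous alkynoate activated by the lactone carbonyl of ring B through the conjugated chain. No ring is closed and no stereocentre is formed; the only new stereo-element, the Ca=Cb double bond, should be E because alkynyl and hydrogen are delivered to the same face of the alkyne, which places the ring-A alkyne trans to the chain. Regioselectivity is needed and is secured by the polarisation of the conjugated lactone (Ca is the electrophilic terminus) acting in the same sense as sterics (CH3 is the smaller alkyne substituent, so palladium ends on Cb next to the diene). Cross-addition over self-addition is needed and is secured because the alkyne of 6 and the new internal alkyne of 27 are both flanked by the ring-A gem-dimethyl and vinylic methyl groups and are poor acceptors, while 6 remains a good donor. Chemoselectivity is needed and is secured because only divalent palladium is present and no base or nucleophile is added, so the vinyl oxirane, the free hydroxyl, the acetate and the lactone should stay untouched.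

**Compound list**

1 | (4R,6R)-4-hydroxy-2,2,6-trimethylcyclohexan-1-one (actinol) | C[C@@H]1C[C@@H](O)CC(C)(C)C1=O | starting material
2 | (4R,6R)-4-{[tert-butyl(dimethyl)silyl]oxy}-2,2,6-trimethylcyclohexan-1-one | C[C@@H]1C[C@@H](O[Si](C)(C)C(C)(C)C)CC(C)(C)C1=O | intermediate
3 | (4R)-4-{[tert-butyl(dimethyl)silyl]oxy}-2,6,6-trimethylcyclohex-1-en-1-yl trifluoromethanesulfonate | CC(C)(C)[Si](C)(C)O[C@@H]1CC(C)=C(OS(=O)(=O)C(F)(F)F)C(C)(C)C1 | intermediate
4 | tert-butyl(dimethyl){[(1R)-3,5,5-trimethyl-4-[(trimethylsilyl)ethynyl]cyclohex-3-en-1-yl]oxy}silane | CC(C)(C)[Si](C)(C)O[C@@H]1CC(C)=C(C#C[Si](C)(C)C)C(C)(C)C1 | intermediate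
5 | (1R)-4-ethynyl-3,5,5-trimethylcyclohex-3-en-1-ol | O[C@@H]1CC(C)=C(C#C)C(C)(C)C1 | intermediate
6 | (1R)-4-ethynyl-3,5,5-trimethylcyclohex-3-en-1-yl acetate | CC(=O)O[C@@H]1CC(C)=C(C#C)C(C)(C)C1 | intermediate
7 | methyl (4R)-4-{[tert-butyl(dimethyl)silyl]oxy}-2,6,6-trimethylcyclohex-1-ene-1-carboxylate | COC(=O)C1=C(C)C[C@@H](O[Si](C)(C)C(C)(C)C)CC1(C)C | intermediate
8 | [(4R)-4-{[tert-butyl(dimethyl)silyl]oxy}-2,6,6-trimethylcyclohex-1-en-1-yl]methanol | OCC1=C(C)C[C@@H](O[Si](C)(C)C(C)(C)C)CC1(C)C | intermediate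
9 | [(1R,4S,6R)-4-{[tert-butyl(dimethyl)silyl]oxy}-2,2,6-trimethyl-7-oxabicyclo[4.1.0]heptan-1-yl]methanol | OC[C@@]12O[C@]1(C)C[C@@H](O[Si](C)(C)C(C)(C)C)CC2(C)C | intermediate
10 | (1S,4S,6R)-4-{[tert-butyl(dimethyl)silyl]oxy}-2,2,6-trimethyl-7-oxabicyclo[4.1.0]heptane-1-carbaldehyde | O=C[C@@]12O[C@]1(C)C[C@@H](O[Si](C)(C)C(C)(C)C)CC2(C)C | intermediate
11 | tert-butyl{[(1R,3S,6R)-6-ethynyl-1,5,5-trimethyl-7-oxabicyclo[4.1.0]heptan-3-yl]oxy}dimethylsilane | C#C[C@@]12O[C@]1(C)C[C@@H](O[Si](C)(C)C(C)(C)C)CC2(C)C | intermediate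
12 | tert-butyl(dimethyl){[(1R,3S,6S)-1,5,5-trimethyl-6-[(E)-2-(4,4,5,5-tetramethyl-1,3,2-dioxaborolan-2-yl)ethenyl]-7-oxabicyclo[4.1.0]heptan-3-yl]oxy}silane | CC1(C)OB(/C=C/[C@@]23O[C@]2(C)C[C@@H](O[Si](C)(C)C(C)(C)C)CC3(C)C)OC1(C)C | intermediate
13 | (1R,3S,6S)-1,5,5-trimethyl-6-[(E)-2-(4,4,5,5-tetramethyl-1,3,2-dioxaborolan-2-yl)ethenyl]-7-oxabicyclo[4.1.0]heptan-3-ol | CC1(C)OB(/C=C/[C@@]23O[C@]2(C)C[C@@H](O)CC3(C)C)OC1(C)C | intermediate
14 | but-2-yn-1-ol | CC#CCO | starting material
15 | but-2-ynal | CC#CC=O | intermediate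
16 | ethyl (2E,4E)-octa-2,4-dien-6-ynoate | CCOC(=O)/C=C/C=C/C#CC | intermediate
17 | (2E,4E)-octa-2,4-dien-6-yn-1-ol | OC/C=C/C=C/C#CC | intermediate
18 | (2E,4E)-octa-2,4-dien-6-ynal | O=C/C=C/C=C/C#CC | intermediate
19 | (2E,4E,6E)-2-methyldeca-2,4,6-trien-8-ynal | O=C/C(C)=C/C=C/C=C/C#CC | intermediate
20 | furan-2(5H)-one | O=C1OCC=C1 | starting material
21 | trans-3,4-dibromodihydrofuran-2(3H)-one (racemic) | O=C1OCC(Br)C1Br | intermediate
22 | 3-bromofuran-2(5H)-one | O=C1OCC=C1Br | intermediate
23 | [(3-bromofuran-2-yl)oxy](tert-butyl)dimethylsilane | CC(C)(C)[Si](C)(C)Oc1occc1Br | intermediate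
24 | 3-bromo-5-[(2E,4E,6E)-1-{[tert-butyl(dimethyl)silyl]oxy}-2-methyldeca-2,4,6-trien-8-yn-1-yl]furan-2(5H)-one (mixture of diastereomers at the two new sp3 centres, both lost in the elimination) | CC#C/C=C/C=C/C=C(C)/C(O[Si](C)(C)C(C)(C)C)C1OC(=O)C(Br)=C1 | intermediate
25 | (5Z)-3-bromo-5-[(2E,4E,6E)-2-methyldeca-2,4,6-trien-8-yn-1-ylidene]furan-2(5H)-one | CC#C/C=C/C=C/C=C(C)/C=C1C=C(Br)C(=O)O/1 | intermediate
26 | (5Z)-3-[(E)-2-{(1S,4S,6R)-4-hydroxy-2,2,6-trimethyl-7-oxabicyclo[4.1.0]heptan-1-yl}ethenyl]-5-[(2E,4E,6E)-2-methyldeca-2,4,6-trien-8-yn-1-ylidene]furan-2(5H)-one | CC#C/C=C/C=C/C=C(C)/C=C1C=C(/C=C/[C@@]23O[C@]2(C)C[C@@H](O)CC3(C)C)C(=O)O/1 | intermediate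
27 | pyrrhoxanthin: ring-A (R)-acetate, ring-C (3S,5R,6S)-epoxy alcohol, all-E chain, Z-ylidenebutenolide | CC(=O)O[C@@H]1CC(C)=C(C#C/C(C)=C/C=C/C=C/C=C(C)/C=C2C=C(/C=C/[C@@]34O[C@]3(C)C[C@@H](O)CC4(C)C)C(=O)O/2)C(C)(C)C1 | target

**Step count and risks**

Total step count: 20. Longest linear sequence: 11 steps (1, 2, 6 to 12, 19, 20).

Steps most likely to fail:

1. Step 20 (Proposed new method). What may go wrong: the triple bond of 26 is activated only through the long conjugated path and may insert into the palladium acetylide too slowly, so that head-to-tail self-addition of 6, palladium hydride-mediated E/Z scrambling of the polyene, or carbopalladation with the opposite regiochemistry take over. Fallback (known chemistry; sets out from 5, returns at 27): the same cross-addition is run on its established acceptor class, Pd(OAc)2/tris(2,6-dimethoxyphenyl)phosphine with ethyl but-2-ynoate, to give the ethyl (2E)-enynoate F1. iBu2AlH gives the diol F2, and MnO2 oxidises only its allylic hydroxyl to the enynal F3. The operations of steps 13 to 16 (Horner–Wadsworth–Emmons reaction with triethyl 4-phosphonocrotonate, iBu2AlH, MnO2, Wittig reaction with Ph3P=C(Me)CHO) then lead through the trienynoate F4, the trienyne diol F5 and the trienynal F6 to the hydroxy tetraenynal F7. Ac2O/pyridine gives the acetoxy tetraenynal F8; condensation with 22 under the conditions of step 18 gives, through the silyl aldol adduct F9, the full-chain bromobutenolide F10; Suzuki–Miyaura coupling of F10 with 13 under the conditions of step 19 gives 27.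

2. Step 18. What may go wrong: Lewis-acid-induced oligomerisation of the electron-rich polyenal, incomplete elimination of the silyl aldol, or poor control of the exocyclic double-bond geometry in the E1cB step. Fallback (Wittig olefination in place of aldol condensation; sets out from 22, returns at 25): radical bromination at C5 (N-bromosuccinimide, (PhCO2)2, CCl4, reflux) gives 3,5-dibromofuran-2(5H)-one F11; PPh3 (toluene, rt) gives the butenolide phosphonium bromide F12; Et3N generates the butenolide ylide F13, which reacts with 19 (CH2Cl2, rt) and, after iodine-catalysed equilibration of the exocyclic double bond to Z, gives 25.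

3. Step 19. What may go wrong: opening of the ylidene lactone by the aqueous base and protodeboronation of 13, both competing with a slow transmetalation. Fallback (base-free Stille coupling; sets out from 10, returns at 26): Takai-type chromium-mediated olefination with (dibromomethyl)tributylstannane (CrCl2, LiI, DMF–THF, rt) gives the silylated E-vinylstannane F14; Bu4NF (THF, 0 °C) gives the hydroxy vinylstannane F15; Stille coupling of F15 with 25 (Pd2(dba)3, AsPh3, N-methylpyrrolidone, rt) gives 26.

**Further compounds**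

F1 | step 20 | ethyl (2E)-5-[(4R)-4-hydroxy-2,6,6-trimethylcyclohex-1-en-1-yl]-3-methylpent-2-en-4-ynoate | CCOC(=O)/C=C(C)/C#CC1=C(C)C[C@@H](O)CC1(C)C
F2 | step 20 | (1R)-4-[(3E)-5-hydroxy-3-methylpent-3-en-1-yn-1-yl]-3,5,5-trimethylcyclohex-3-en-1-ol | OC/C=C(C)/C#CC1=C(C)C[C@@H](O)CC1(C)C
F3 | step 20 | (2E)-5-[(4R)-4-hydroxy-2,6,6-trimethylcyclohex-1-en-1-yl]-3-methylpent-2-en-4-ynal | O=C/C=C(C)/C#CC1=C(C)C[C@@H](O)CC1(C)C
F4 | step 20 | ethyl (2E,4E,6E)-9-[(4R)-4-hydroxy-2,6,6-trimethylcyclohex-1-en-1-yl]-7-methylnona-2,4,6-trien-8-ynoate | CCOC(=O)/C=C/C=C/C=C(C)/C#CC1=C(C)C[C@@H](O)CC1(C)C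
F5 | step 20 | (1R)-4-[(3E,5E,7E)-9-hydroxy-3-methylnona-3,5,7-trien-1-yn-1-yl]-3,5,5-trimethylcyclohex-3-en-1-ol | OC/C=C/C=C/C=C(C)/C#CC1=C(C)C[C@@H](O)CC1(C)C
F6 | step 20 | (2E,4E,6E)-9-[(4R)-4-hydroxy-2,6,6-trimethylcyclohex-1-en-1-yl]-7-methylnona-2,4,6-trien-8-ynal | O=C/C=C/C=C/C=C(C)/C#CC1=C(C)C[C@@H](O)CC1(C)C
F7 | step 20 | (2E,4E,6E,8E)-11-[(4R)-4-hydroxy-2,6,6-trimethylcyclohex-1-en-1-yl]-2,9-dimethylundeca-2,4,6,8-tetraen-10-ynal | O=C/C(C)=C/C=C/C=C/C=C(C)/C#CC1=C(C)C[C@@H](O)CC1(C)C
F8 | step 20 | (1R)-4-[(3E,5E,7E,9E)-3,10-dimethyl-11-oxoundeca-3,5,7,9-tetraen-1-yn-1-yl]-3,5,5-trimethylcyclohex-3-en-1-yl acetate | O=C/C(C)=C/C=C/C=C/C=C(C)/C#CC1=C(C)C[C@@H](OC(C)=O)CC1(C)C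
F9 | step 20 | (1R)-4-[(3E,5E,7E,9E)-11-(4-bromo-5-oxo-2,5-dihydrofuran-2-yl)-11-{[tert-butyl(dimethyl)silyl]oxy}-3,10-dimethylundeca-3,5,7,9-tetraen-1-yn-1-yl]-3,5,5-trimethylcyclohex-3-en-1-yl acetate (mixture of diastereomers) | CC(=O)O[C@@H]1CC(C)=C(C#C/C(C)=C/C=C/C=C/C=C(C)/C(O[Si](C)(C)C(C)(C)C)C2OC(=O)C(Br)=C2)C(C)(C)C1
F10 | step 20 | (1R)-4-[(3E,5E,7E,9E,11Z)-11-(4-bromo-5-oxofuran-2(5H)-ylidene)-3,10-dimethylundeca-3,5,7,9-tetraen-1-yn-1-yl]-3,5,5-trimethylcyclohex-3-en-1-yl acetate | CC(=O)O[C@@H]1CC(C)=C(C#C/C(C)=C/C=C/C=C/C=C(C)/C=C2C=C(Br)C(=O)O/2)C(C)(C)C1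
F11 | step 18 | 3,5-dibromofuran-2(5H)-one (racemic) | O=C1OC(Br)C=C1Br
F12 | step 18 | (4-bromo-5-oxo-2,5-dihydrofuran-2-yl)triphenylphosphonium bromide | O=C1OC([P+](c2ccccc2)(c2ccccc2)c2ccccc2)C=C1Br.[Br-]
F13 | step 18 | 3-bromo-5-(triphenyl-λ5-phosphanylidene)furan-2(5H)-one | O=C1OC(=P(c2ccccc2)(c2ccccc2)c2ccccc2)C=C1Br
F14 | step 19 | tert-butyl(dimethyl){[(1R,3S,6S)-1,5,5-trimethyl-6-[(E)-2-(tributylstannyl)ethenyl]-7-oxabicyclo[4.1.0]heptan-3-yl]oxy}silane | CCCC[Sn](CCCC)(CCCC)/C=C/[C@@]12O[C@]1(C)C[C@@H](O[Si](C)(C)C(C)(C)C)CC2(C)C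
F15 | step 19 | (1R,3S,6S)-1,5,5-trimethyl-6-[(E)-2-(tributylstannyl)ethenyl]-7-oxabicyclo[4.1.0]heptan-3-ol | CCCC[Sn](CCCC)(CCCC)/C=C/[C@@]12O[C@]1(C)C[C@@H](O)CC2(C)C
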